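**Retrosynthetic overview**
1. The C8 ester (protected Roche acid) and the exocyclic methylene are installed last on the finished ten-membered lactone.
2. The ten-membered carbocycle is closed second, by ring-closing metathesis forming the ring-cis (Z) C1=C10 olefin of a trans-γ-lactone diene.
3. The C8 carbinol and methallyl arm come from a lactone aldehyde by allylation, oxidation and Felkin-controlled reduction.
4. The γ-lactone is formed first: an intermolecular Evans syn-aldol of a succinate imide with a C1–C6 enal makes the C6–C7 bond (key step) and lactonises to the trans-lactone.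
5. The enal comes from (R)-epichlorohydrin (C2 stereocentre) and a zirconium-catalysed alkyne carboalumination (E-C4=C5).

Assumption: the six starting materials named below are taken as cheap commercial compounds. TBSO = tert-butyldimethylsilyloxy, TESO = triethylsilyloxy; "C1–C15" in the comments is germacrane numbering (lactone O on C6, ester O on C8, OH on C2).

**Step 1**
Reactants: 1 (R)-2-(chloromethyl)oxirane [(R)-epichlorohydrin]; 2 ethynyltrimethylsilane
Product: 3 (R)-1-chloro-5-(trimethylsilyl)pent-4-yn-2-ol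
Conditions: n-BuLi, THF, −78 °C; BF3·OEt2; then 1, −78 °C; aq. work-up
Reagents that add atoms: none
Why: BF3-promoted (Yamaguchi) alkynylation opens the epoxide by SN2 at its unsubstituted carbon, so the stereocentre (future C2) is not touched.

**Step 2**
Reactants: 3 (R)-1-chloro-5-(trimethylsilyl)pent-4-yn-2-ol
Product: 5 (R)-6-(trimethylsilyl)hex-1-en-5-yn-3-ol, via epoxide 4 (not isolated)
Conditions: Me3S+ I− (3.5 equiv), n-BuLi, THF, −10 °C → rt
Reagents that add atoms: trimethylsulfonium iodide, C[S+](C)C.[I-]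
Why: excess dimethylsulfonium methylide closes the chlorohydrin to the terminal epoxide and then opens it at CH2 with loss of Me2S (Corey–Chaykovsky-type one-carbon homologation to the allylic alcohol), leaving the carbinol centre unchanged.

**Step 3**
Reactants: 5 (R)-6-(trimethylsilyl)hex-1-en-5-yn-3-ol
Product: 6 (R)-tert-butyldimethyl{[6-(trimethylsilyl)hex-1-en-5-yn-3-yl]oxy}silane
Conditions: t-BuMe2SiCl, imidazole, DMF, rt
Reagents that add atoms: tert-butyldimethylsilyl chloride, CC(C)(C)[Si](C)(C)Cl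
Why: standard silylation protects the C2 hydroxyl for the organometallic steps that follow.

**Step 4**
Reactants: 6 (R)-tert-butyldimethyl{[6-(trimethylsilyl)hex-1-en-5-yn-3-yl]oxy}silane
Product: 7 (R)-tert-butyl(hex-1-en-5-yn-3-yloxy)dimethylsilane
Conditions: K2CO3, MeOH, rt
Reagents that add atoms: none
Why: methanolysis removes only the alkynyl C–Si group; the O-silyl ether is stable to these conditions.

**Step 5**
Reactants: 7 (R)-tert-butyl(hex-1-en-5-yn-3-yloxy)dimethylsilane
Product: 10 (2E,5R)-5-TBSO-3-methylhepta-2,6-dien-1-ol, via alkenylalane 8 (not isolated), via lithium alkenylaluminate 9 (not isolated)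
Conditions: Me3Al, Cp2ZrCl2 (0.25 equiv), CH2Cl2, 0 °C → rt; strip excess Me3Al; n-BuLi, hexane/THF, −78 → 0 °C; (CH2O)n, rt; Rochelle-salt work-up
Reagents that add atoms: trimethylaluminium, C[Al](C)C; paraformaldehyde (formaldehyde), C=O
Why: Negishi carboalumination adds Me–Al syn across the terminal alkyne (methyl to the internal carbon), and the ate complex traps formaldehyde with retention, which fixes the E-C4=C5 olefin.

**Step 6**
Reactants: 10 (2E,5R)-5-TBSO-3-methylhepta-2,6-dien-1-ol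
Product: 11 (2E,5R)-5-TBSO-3-methylhepta-2,6-dienal
Conditions: activated MnO2, CH2Cl2, rt
Reagents that add atoms: none
Why: MnO2 oxidises the allylic alcohol selectively to the enal without E/Z isomerisation.

**Step 7**
Reactants: 12 (S)-4-benzyloxazolidin-2-one; 13 methyl 4-chloro-4-oxobutanoate
Product: 14 methyl 4-[(S)-4-benzyl-2-oxooxazolidin-3-yl]-4-oxobutanoate
Conditions: n-BuLi, THF, −78 °C; then 13, −78 → 0 °C
Reagents that add atoms: none
Why: N-acylation of the lithiated oxazolidinone by the acid chloride gives the succinate imide for the Evans aldol.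

**Step 8 (key step)**
Reactants: 14 methyl 4-[(S)-4-benzyl-2-oxooxazolidin-3-yl]-4-oxobutanoate; 11 (2E,5R)-5-TBSO-3-methylhepta-2,6-dienal
Product: 17 (S)-4-benzyl-3-({(2R,3S)-2-[(1E,4R)-4-TBSO-2-methylhexa-1,5-dien-1-yl]-5-oxotetrahydrofuran-3-yl}carbonyl)oxazolidin-2-one, via boron enolate 15 (not isolated), via syn-aldol hydroxy ester 16 (not isolated)
Conditions: Bu2BOTf, i-Pr2NEt, CH2Cl2, 0 °C; 11, −78 → 0 °C; pH 7 buffer, MeOH, H2O2, 0 °C; then PPTS (cat.), CH2Cl2, rt
Reagents that add atoms: none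
Why: Evans syn-aldol — the Z-boron enolate of the imide (not the ester) reacts through a Zimmerman–Traxler chair on the face away from the benzyl group, setting C6 (R) and C7, and the γ-hydroxy ester then closes to the trans-γ-lactone.

**Step 9**
Reactants: 17 (the lactone imide from step 8)
Product: 18 (2R,3S)-2-[(1E,4R)-4-TBSO-2-methylhexa-1,5-dien-1-yl]-5-oxotetrahydrofuran-3-carboxylic acid
Conditions: LiOH, H2O2, THF/H2O, 0 °C; Na2SO3; HCl to pH 3
Reagents that add atoms: hydrogen peroxide, OO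
Why: LiOOH cleaves the exocyclic imide carbonyl selectively (Evans auxiliary removal), and any opened lactone re-closes on acidification because only the five-membered ring can form.

**Step 10**
Reactants: 18 (the lactone acid from step 9)
Product: 20 (4R,5R)-4-(hydroxymethyl)-5-[(1E,4R)-4-TBSO-2-methylhexa-1,5-dien-1-yl]dihydrofuran-2(3H)-one, via mixed carbonic anhydride 19 (not isolated)
Conditions: i-BuOCOCl, N-methylmorpholine, THF, −15 °C; then NaBH4, H2O, 0 °C, 15 min
Reagents that add atoms: none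
Why: mixed-anhydride activation lets NaBH4 reduce the acid to the primary alcohol (C8) without touching the lactone or the alkenes, which borane would hydroborate.

**Step 11**
Reactants: 20 (the hydroxymethyl lactone from step 10)
Product: 21 (2R,3S)-2-[(1E,4R)-4-TBSO-2-methylhexa-1,5-dien-1-yl]-5-oxotetrahydrofuran-3-carbaldehyde
Conditions: Dess–Martin periodinane, NaHCO3, CH2Cl2, 0 °C → rt
Reagents that add atoms: none
Why: buffered Dess–Martin oxidation gives the aldehyde under non-basic conditions, avoiding β-elimination of the lactone oxygen; the trans arrangement at C7 is the thermodynamic one.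

**Step 12**
Reactants: 21 (the lactone aldehyde from step 11); 22 3-bromo-2-methylprop-1-ene
Product: 23 (4R,5R)-4-(1-hydroxy-3-methylbut-3-en-1-yl)-5-[(1E,4R)-4-TBSO-2-methylhexa-1,5-dien-1-yl]dihydrofuran-2(3H)-one as a mixture of C8 epimers
Conditions: Zn dust, THF/sat. aq. NH4Cl, 0 °C → rt
Reagents that add atoms: none
Why: aqueous Barbier carbonyl allylation with the symmetrical methallyl unit adds C9, C10 and C14 chemoselectively to the aldehyde; the C8 configuration is not needed because the centre is reset in steps 13 and 14.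

**Step 13**
Reactants: 23 (the epimeric homoallylic alcohols from step 12)
Product: 24 (4S,5R)-4-(3-methylbut-3-enoyl)-5-[(1E,4R)-4-TBSO-2-methylhexa-1,5-dien-1-yl]dihydrofuran-2(3H)-one
Conditions: Dess–Martin periodinane, NaHCO3, CH2Cl2, 0 °C
Reagents that add atoms: none
Why: buffered Dess–Martin oxidation converges both epimers to the β,γ-unsaturated ketone without moving the double bond into conjugation.

**Step 14**
Reactants: 24 (the ketone from step 13)
Product: 25 (4R,5R)-4-[(1R)-1-hydroxy-3-methylbut-3-en-1-yl]-5-[(1E,4R)-4-TBSO-2-methylhexa-1,5-dien-1-yl]dihydrofuran-2(3H)-one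
Conditions: Li[HB(s-Bu)3] (L-Selectride), THF, −78 °C; sat. aq. NH4Cl at −78 °C
Reagents that add atoms: none
Why: Felkin–Anh reduction — the bulky, non-chelating hydride attacks anti to the C7–C6 ring bond (the largest α-substituent), giving the 8R carbinol (C8-O anti to C6-O along the chain).

**Step 15**
Reactants: 25 (the 8R alcohol from step 14)
Product: 26 (4S,5R)-4-[(1R)-3-methyl-1-TESO-but-3-en-1-yl]-5-[(1E,4R)-4-TBSO-2-methylhexa-1,5-dien-1-yl]dihydrofuran-2(3H)-one
Conditions: Et3SiOTf, 2,6-lutidine, CH2Cl2, −78 °C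
Reagents that add atoms: triethylsilyl trifluoromethanesulfonate, CC[Si](CC)(CC)OS(=O)(=O)C(F)(F)F
Why: silylation blocks the C8 hydroxyl (no translactonisation, no alkoxide in step 17) with a group that can later be removed in the presence of the C2 TBS ether.

**Step 16**
Reactants: 26 (the TES-protected diene from step 15)
Product: 27 (3aS,4R,6Z,8R,10E,11aR)-6,10-dimethyl-8-TBSO-4-TESO-3a,4,5,8,9,11a-hexahydrocyclodeca[b]furan-2(3H)-one
Conditions: second-generation Grubbs catalyst (H2IMes)(PCy3)Cl2Ru=CHPh (15 mol % in portions), 1,4-benzoquinone (cat.), toluene (1 mM), 80 °C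
Reagents that add atoms: none
Why: ring-closing metathesis joins the C1 vinyl group and the C10 1,1-disubstituted olefin with loss of ethene; the ten-membered ring already holding the E-C4=C5 olefin accommodates the new trisubstituted olefin as the ring-cis (Z) isomer.

**Step 17**
Reactants: 27 (the macrocyclic lactone from step 16)
Product: 30 (3aS,4R,6Z,8R,10E,11aR)-6,10-dimethyl-3-methylidene-8-TBSO-4-TESO-3a,4,5,8,9,11a-hexahydrocyclodeca[b]furan-2(3H)-one, via Mannich base 28 (not isolated), via ammonium iodide 29 (not isolated)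
Conditions: LiN(i-Pr)2, THF, −78 °C; CH2=NMe2+ I−, −78 °C → rt; MeI, MeOH, rt; aq. NaHCO3/CH2Cl2, rt
Reagents that add atoms: Eschenmoser's salt (N,N-dimethylmethyleneiminium iodide), C=[N+](C)C.[I-]
Why: Mannich reaction of the lactone enolate followed by quaternisation and Hofmann-type elimination gives only the exocyclic methylene; the C11 centre formed on the way is destroyed.

**Step 18**
Reactants: 30 (the α-methylene lactone from step 17)
Product: 31 (3aR,4R,6Z,8R,10E,11aR)-4-hydroxy-6,10-dimethyl-3-methylidene-8-TBSO-3a,4,5,8,9,11a-hexahydrocyclodeca[b]furan-2(3H)-one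
Conditions: PPTS (cat.), MeOH/CH2Cl2 (1:4), 0 °C
Reagents that add atoms: none
Why: mild acid methanolysis cleaves the triethylsilyl ether much faster than the secondary TBS ether, freeing only the C8 hydroxyl.

**Step 19**
Reactants: 32 methyl (S)-3-hydroxy-2-methylpropanoate
Product: 33 methyl (S)-3-TBSO-2-methylpropanoate
Conditions: t-BuMe2SiCl, imidazole, CH2Cl2, rt
Reagents that add atoms: tert-butyldimethylsilyl chloride, CC(C)(C)[Si](C)(C)Cl
Why: silylation protects the primary hydroxyl of the chiral-pool side chain; the stereocentre is not involved.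

**Step 20**
Reactants: 33 methyl (S)-3-TBSO-2-methylpropanoate
Product: 34 (S)-3-TBSO-2-methylpropanoic acid
Conditions: LiOH, THF/MeOH/H2O, 0 °C; HCl to pH 4
Reagents that add atoms: lithium hydroxide, [Li+].[OH-]
Why: cold saponification gives the acid without epimerising the α-centre or eliminating the β-silyloxy group.

**Step 21**
Reactants: 31 (the C8 alcohol from step 18); 34 (S)-3-TBSO-2-methylpropanoic acid
Product: 36 (3aR,4R,6Z,8R,10E,11aR)-6,10-dimethyl-3-methylidene-2-oxo-8-TBSO-2,3,3a,4,5,8,9,11a-octahydrocyclodeca[b]furan-4-yl (S)-3-TBSO-2-methylpropanoate, via Yamaguchi mixed anhydride 35 (not isolated)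
Conditions: 2,4,6-trichlorobenzoyl chloride, Et3N, THF, rt; then 31, DMAP, toluene, rt
Reagents that add atoms: none
Why: Yamaguchi esterification acylates the hindered secondary C8 hydroxyl with retention at C8 and without racemising the acid.

**Step 22**
Reactants: 36 (the bis-silyl ether from step 21)
Product: 37 (3aR,4R,6Z,8R,10E,11aR)-8-hydroxy-6,10-dimethyl-3-methylidene-2-oxo-2,3,3a,4,5,8,9,11a-octahydrocyclodeca[b]furan-4-yl (S)-3-hydroxy-2-methylpropanoate (target, CNP0254953.1)
Conditions: HF·pyridine, pyridine, THF, 0 °C → rt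
Reagents that add atoms: none
Why: buffered fluoride desilylation removes both TBS groups without base-induced elimination of the β-hydroxy ester or addition to the methylene lactone.

**Compound list**
1 | (R)-2-(chloromethyl)oxirane [(R)-epichlorohydrin] | ClC[C@H]1CO1 | starting material
2 | ethynyltrimethylsilane | C#C[Si](C)(C)C | starting material
3 | (R)-1-chloro-5-(trimethylsilyl)pent-4-yn-2-ol | ClC[C@H](O)CC#C[Si](C)(C)C | intermediate
4 | (R)-2-[3-(trimethylsilyl)prop-2-yn-1-yl]oxirane | C1[C@H](O1)CC#C[Si](C)(C)C | intermediate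
5 | (R)-6-(trimethylsilyl)hex-1-en-5-yn-3-ol | C=C[C@H](O)CC#C[Si](C)(C)C | intermediate
6 | (R)-tert-butyldimethyl{[6-(trimethylsilyl)hex-1-en-5-yn-3-yl]oxy}silane | C=C[C@H](O[Si](C)(C)C(C)(C)C)CC#C[Si](C)(C)C | intermediate
7 | (R)-tert-butyl(hex-1-en-5-yn-3-yloxy)dimethylsilane | C=C[C@H](O[Si](C)(C)C(C)(C)C)CC#C | intermediate
8 | dimethyl[(1E,4R)-4-TBSO-2-methylhexa-1,5-dien-1-yl]alane | C=C[C@H](O[Si](C)(C)C(C)(C)C)C/C(C)=C/[Al](C)C | intermediate
9 | lithium butyl(dimethyl)[(1E,4R)-4-TBSO-2-methylhexa-1,5-dien-1-yl]aluminate | [Li+].C=C[C@H](O[Si](C)(C)C(C)(C)C)C/C(C)=C/[Al-](C)(C)CCCC | intermediate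
10 | (2E,5R)-5-TBSO-3-methylhepta-2,6-dien-1-ol | C=C[C@H](O[Si](C)(C)C(C)(C)C)C/C(C)=C/CO | intermediate
11 | (2E,5R)-5-TBSO-3-methylhepta-2,6-dienal | C=C[C@H](O[Si](C)(C)C(C)(C)C)C/C(C)=C/C=O | intermediate
12 | (S)-4-benzyloxazolidin-2-one | O=C1N[C@@H](Cc2ccccc2)CO1 | starting material
13 | methyl 4-chloro-4-oxobutanoate | COC(=O)CCC(Cl)=O | starting material
14 | methyl 4-[(S)-4-benzyl-2-oxooxazolidin-3-yl]-4-oxobutanoate | COC(=O)CCC(=O)N1C(=O)OC[C@@H]1Cc2ccccc2 | intermediate
15 | (Z)-dibutylboron enolate of 14 (B–O cis to CH2CO2Me) | CCCCB(CCCC)O/C(=C\CC(=O)OC)N1C(=O)OC[C@@H]1Cc2ccccc2 | intermediate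
16 | methyl (3S,4R,5E,8R)-3-{[(S)-4-benzyl-2-oxooxazolidin-3-yl]carbonyl}-4-hydroxy-6-methyl-8-TBSO-deca-5,9-dienoate | COC(=O)C[C@H](C(=O)N1C(=O)OC[C@@H]1Cc2ccccc2)[C@H](O)/C=C(\C)C[C@@H](O[Si](C)(C)C(C)(C)C)C=C | intermediate
17 | (S)-4-benzyl-3-({(2R,3S)-2-[(1E,4R)-4-TBSO-2-methylhexa-1,5-dien-1-yl]-5-oxotetrahydrofuran-3-yl}carbonyl)oxazolidin-2-one (trans-lactone) | O=C1O[C@H](/C=C(\C)C[C@@H](O[Si](C)(C)C(C)(C)C)C=C)[C@H](C1)C(=O)N1C(=O)OC[C@@H]1Cc2ccccc2 | intermediate
18 | (2R,3S)-2-[(1E,4R)-4-TBSO-2-methylhexa-1,5-dien-1-yl]-5-oxotetrahydrofuran-3-carboxylic acid | O=C1O[C@H](/C=C(\C)C[C@@H](O[Si](C)(C)C(C)(C)C)C=C)[C@H](C1)C(=O)O | intermediate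
19 | isobutyl carbonic anhydride of 18 | O=C1O[C@H](/C=C(\C)C[C@@H](O[Si](C)(C)C(C)(C)C)C=C)[C@H](C1)C(=O)OC(=O)OCC(C)C | intermediate
20 | (4R,5R)-4-(hydroxymethyl)-5-[(1E,4R)-4-TBSO-2-methylhexa-1,5-dien-1-yl]dihydrofuran-2(3H)-one | O=C1O[C@H](/C=C(\C)C[C@@H](O[Si](C)(C)C(C)(C)C)C=C)[C@H](C1)CO | intermediate
21 | (2R,3S)-2-[(1E,4R)-4-TBSO-2-methylhexa-1,5-dien-1-yl]-5-oxotetrahydrofuran-3-carbaldehyde | O=C1O[C@H](/C=C(\C)C[C@@H](O[Si](C)(C)C(C)(C)C)C=C)[C@H](C1)C=O | intermediate
22 | 3-bromo-2-methylprop-1-ene | C=C(C)CBr | starting material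
23 | (4R,5R)-4-(1-hydroxy-3-methylbut-3-en-1-yl)-5-[(1E,4R)-4-TBSO-2-methylhexa-1,5-dien-1-yl]dihydrofuran-2(3H)-one (both C8 epimers) | O=C1O[C@H](/C=C(\C)C[C@@H](O[Si](C)(C)C(C)(C)C)C=C)[C@H](C1)C(O)CC(C)=C | intermediate
24 | (4S,5R)-4-(3-methylbut-3-enoyl)-5-[(1E,4R)-4-TBSO-2-methylhexa-1,5-dien-1-yl]dihydrofuran-2(3H)-one | O=C1O[C@H](/C=C(\C)C[C@@H](O[Si](C)(C)C(C)(C)C)C=C)[C@H](C1)C(=O)CC(C)=C | intermediate
25 | (4R,5R)-4-[(1R)-1-hydroxy-3-methylbut-3-en-1-yl]-5-[(1E,4R)-4-TBSO-2-methylhexa-1,5-dien-1-yl]dihydrofuran-2(3H)-one | O=C1O[C@H](/C=C(\C)C[C@@H](O[Si](C)(C)C(C)(C)C)C=C)[C@H](C1)[C@H](O)CC(C)=C | intermediate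
26 | (4S,5R)-4-[(1R)-3-methyl-1-TESO-but-3-en-1-yl]-5-[(1E,4R)-4-TBSO-2-methylhexa-1,5-dien-1-yl]dihydrofuran-2(3H)-one | O=C1O[C@H](/C=C(\C)C[C@@H](O[Si](C)(C)C(C)(C)C)C=C)[C@H](C1)[C@H](O[Si](CC)(CC)CC)CC(C)=C | intermediate
27 | (3aS,4R,6Z,8R,10E,11aR)-6,10-dimethyl-8-TBSO-4-TESO-3a,4,5,8,9,11a-hexahydrocyclodeca[b]furan-2(3H)-one | C1C(=O)O[C@@H]2/C=C(\C)C[C@@H](O[Si](C)(C)C(C)(C)C)/C=C(/C)C[C@@H](O[Si](CC)(CC)CC)[C@@H]12 | intermediate
28 | 3-[(dimethylamino)methyl] derivative of 27 (C3 epimers) | CN(C)CC1C(=O)O[C@@H]2/C=C(\C)C[C@@H](O[Si](C)(C)C(C)(C)C)/C=C(/C)C[C@@H](O[Si](CC)(CC)CC)[C@@H]12 | intermediate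
29 | N-methyl quaternary ammonium iodide of 28 | C[N+](C)(C)CC1C(=O)O[C@@H]2/C=C(\C)C[C@@H](O[Si](C)(C)C(C)(C)C)/C=C(/C)C[C@@H](O[Si](CC)(CC)CC)[C@@H]12.[I-] | intermediate
30 | (3aS,4R,6Z,8R,10E,11aR)-6,10-dimethyl-3-methylidene-8-TBSO-4-TESO-3a,4,5,8,9,11a-hexahydrocyclodeca[b]furan-2(3H)-one | C=C1C(=O)O[C@@H]2/C=C(\C)C[C@@H](O[Si](C)(C)C(C)(C)C)/C=C(/C)C[C@@H](O[Si](CC)(CC)CC)[C@@H]12 | intermediate
31 | (3aR,4R,6Z,8R,10E,11aR)-4-hydroxy-6,10-dimethyl-3-methylidene-8-TBSO-3a,4,5,8,9,11a-hexahydrocyclodeca[b]furan-2(3H)-one | C=C1C(=O)O[C@@H]2/C=C(\C)C[C@@H](O[Si](C)(C)C(C)(C)C)/C=C(/C)C[C@@H](O)[C@@H]12 | intermediate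
32 | methyl (S)-3-hydroxy-2-methylpropanoate | C[C@@H](CO)C(=O)OC | starting material
33 | methyl (S)-3-TBSO-2-methylpropanoate | C[C@@H](CO[Si](C)(C)C(C)(C)C)C(=O)OC | intermediate
34 | (S)-3-TBSO-2-methylpropanoic acid | C[C@@H](CO[Si](C)(C)C(C)(C)C)C(=O)O | intermediate
35 | (S)-3-TBSO-2-methylpropanoic 2,4,6-trichlorobenzoic anhydride | C[C@@H](CO[Si](C)(C)C(C)(C)C)C(=O)OC(=O)c1c(Cl)cc(Cl)cc1Cl | intermediate
36 | (3aR,4R,6Z,8R,10E,11aR)-6,10-dimethyl-3-methylidene-2-oxo-8-TBSO-2,3,3a,4,5,8,9,11a-octahydrocyclodeca[b]furan-4-yl (S)-3-TBSO-2-methylpropanoate | C=C1C(=O)O[C@@H]2/C=C(\C)C[C@@H](O[Si](C)(C)C(C)(C)C)/C=C(/C)C[C@@H](OC(=O)[C@@H](C)CO[Si](C)(C)C(C)(C)C)[C@@H]12 | intermediate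
37 | (3aR,4R,6Z,8R,10E,11aR)-8-hydroxy-6,10-dimethyl-3-methylidene-2-oxo-2,3,3a,4,5,8,9,11a-octahydrocyclodeca[b]furan-4-yl (S)-3-hydroxy-2-methylpropanoate | C=C1C(=O)O[C@@H]2/C=C(\C)C[C@@H](O)/C=C(/C)C[C@@H](OC(=O)[C@@H](C)CO)[C@@H]12 | target

**Step count**
Total: 22 steps. Longest linear sequence: 19 steps (steps 1–6, 8–18, 21, 22).

**Three steps most likely to fail, with fallbacks**

Step 16 (ring-closing metathesis). The ring is strained, one partner is a 1,1-disubstituted olefin, and dimerisation or failure to cyclise is the main danger. The fallback reverses the order of ring construction, closing the carbocycle on an open-chain precursor and rebuilding the lactone afterwards. It sets out from 26: LiBH4 in THF at 0 °C reduces the lactone to the seco-diol F1, in which the two olefin-bearing chains are no longer held trans on a rigid five-membered ring. Metathesis of the seco-diol with the same ruthenium carbene at high dilution gives the macrocyclic diol F2. TEMPO with PhI(OAc)2 in CH2Cl2 then oxidises only the primary alcohol; the hydroxy aldehyde closes onto the C6 hydroxyl as the lactol F3 (the C8 oxygen is silylated), which is oxidised further in the same flask to lactone 27, where the route is rejoined.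

Step 14 (Felkin reduction of the β,γ-unsaturated ketone). The risks are a poor facial ratio and base-induced migration of the double bond into conjugation. The fallback sets C8 during the C–C bond formation under reagent control instead of by reduction. It sets out from aldehyde 21: asymmetric methallylboration with B-methallyldiisopinocampheylborane, made from (+)-Ipc2BOMe and CH2=C(CH3)CH2MgCl (Et2O, −78 °C; NaBO3·4H2O work-up), the antipode expected to deliver the methallyl group to the Re face, gives the 8R alcohol 25 directly. Compounds 23 and 24 are bypassed, the route is rejoined at 25, and no compound outside the list is formed (F0).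

Step 17 (enolate methylenation on the macrocycle). The strong base could cause elimination or translactonisation, and the Mannich alkylation may be sluggish in the ten-membered ring. The fallback avoids the enolate: it sets out from 27, which is heated with tert-butoxybis(dimethylamino)methane (Bredereck's reagent, toluene, 80 °C) to give the α-(dimethylaminomethylene) lactone F4. Conjugate reduction with i-Bu2AlH (THF, −78 °C) and mild acidic work-up expels dimethylamine and gives the α-methylene lactone 30, where the route is rejoined.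

**Further compounds**
F0 | step 14 | none | none
F1 | step 16 | seco-diol from 26: (3S,4R,5E,8R)-6-methyl-3-[(1R)-3-methyl-1-TESO-but-3-en-1-yl]-8-TBSO-deca-5,9-diene-1,4-diol | OCC[C@@H]([C@H](O)/C=C(\C)C[C@@H](O[Si](C)(C)C(C)(C)C)C=C)[C@H](O[Si](CC)(CC)CC)CC(C)=C
F2 | step 16 | macrocyclic diol: (1Z,5E)-cyclodeca-1,5-diene carrying the C6 hydroxyl, the C7 2-hydroxyethyl group, C8-OTES and C2-OTBS with the configurations of 27 | OCC[C@H]1[C@H](O)/C=C(\C)C[C@@H](O[Si](C)(C)C(C)(C)C)/C=C(/C)C[C@H]1O[Si](CC)(CC)CC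
F3 | step 16 | lactol of 27 (C12 hemiacetal, both anomers) | C1C(O)O[C@@H]2/C=C(\C)C[C@@H](O[Si](C)(C)C(C)(C)C)/C=C(/C)C[C@@H](O[Si](CC)(CC)CC)[C@@H]12
F4 | step 17 | 3-[(dimethylamino)methylidene] derivative of 27 | CN(C)C=C1C(=O)O[C@@H]2/C=C(\C)C[C@@H](O[Si](C)(C)C(C)(C)C)/C=C(/C)C[C@@H](O[Si](CC)(CC)CC)[C@@H]12
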